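**Retrosynthetic overview**

1. Target 34 ⇐ desilylation and N-hydroxylation of trienone 30 ⇐ aldol condensation of the 3-acetyl group of pyridone 17 with dienal 28 (forms C2'=C3' of the acyl chain). C8' comes from an oxazolidinone-controlled hydroxymethylation of a butanoyl imide.
2. The cis-1,4-dihydroxycyclohexyl ring is the former aryl ring: phenol 12 ⇒ p-quinol 13 (PhI(OAc)2) ⇒ ketone 14 (H2) ⇒ cis-diol 15 (NaBH4).
3. Feature: pyridone N1, C6 and C5 with its carbocycle are the N, Cα and Cβ(aryl) of a β-aryl-α-amino acid. The lactam N1–C2–C3–C4–C5–C6 is therefore a 3-acetyltetramic acid ring (N1–C2–C3–C4–Cα) with Cβ inserted between C4 and Cα.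
4. Key disconnection: pyridone 11 ⇐ dihydropyridone 10 ⇐ radical 1,2-shift of C4 from Cα to Cβ in 5-[bromo(4-methoxyphenyl)methyl]-3-acetyltetramic acid 9 (forms C4–Cβ, breaks C4–Cα).
5. 9 ⇐ carbinol 8 ⇐ Lacey–Dieckmann closure of acetoacetamide 7 (isocyanoacetate aldol, then diketene). Ring order: aryl ring bought; five-membered lactam (step 4); six-membered lactam by expansion (step 6); carbocycle saturated last (steps 9–11).

Key step: step 6

Remark (stereochemical reading): the cyclohexane descriptors of the target correspond to the cis-1,4-diol, with both hydroxyls on one face and the pyridone trans to the secondary hydroxyl; the side-chain centre is 8'R.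

Remark (racemates): 3–10 are racemic. 3–8 are drawn as one enantiomer of the expected diastereomer, 9 and 10 without descriptors. Nothing is separated because steps 6 and 7 erase these centres.

**Route**

Step 1
Reactants: 1 (methyl isocyanoacetate) and 2 (4-methoxybenzaldehyde)
Product: 3 methyl (4S*,5R*)-5-(4-methoxyphenyl)-4,5-dihydro-1,3-oxazole-4-carboxylate (racemic trans)
Conditions: CuCl (5 mol %), PPh3 (10 mol %), i-Pr2NEt (10 mol %), CH2Cl2, rt
Reagents that add atoms: none
Why: Aldol addition of the copper-bound α-isocyano ester enolate to the aldehyde, then closure of the alkoxide onto the isocyanide carbon (isocyanoacetate aldol reaction), should give the trans-oxazoline as a masked β-hydroxy-α-amino ester; its relative configuration does not matter because both centres are destroyed in steps 6 and 7.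

Step 2
Reactants: 3
Product: 5 methyl (2S*,3R*)-2-amino-3-hydroxy-3-(4-methoxyphenyl)propanoate hydrochloride, via O-formyl ammonium chloride 4 (not isolated)
Conditions: conc. HCl (3 equiv), MeOH, rt to 45 °C; evaporate
Reagents that add atoms: hydrogen chloride, Cl (chloride of 4 and 5); water, O (formyl oxygen of 4 only)
Why: Acid hydrolysis of the 2-oxazoline opens the protonated ring at C2–N to the O-formyl ammonium salt, and acid-catalysed transesterification with methanol removes the formyl group without touching the bonds at the two stereocentres, while the neighbouring ammonium group disfavours ionisation of the anisylic alcohol.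

Step 3
Reactants: 5 and 6 (diketene)
Product: 7 methyl (2S*,3R*)-3-hydroxy-3-(4-methoxyphenyl)-2-(3-oxobutanoylamino)propanoate
Conditions: Et3N (1.05 equiv), CH2Cl2, 0 °C
Reagents that add atoms: none
Why: The liberated primary amine opens the β-lactone of diketene at the acyl carbon (N-acetoacetylation) much faster than the secondary alcohol can at 0 °C without an acylation catalyst.

Step 4
Reactants: 7
Product: 8 (5S*)-3-acetyl-4-hydroxy-5-[(R*)-hydroxy(4-methoxyphenyl)methyl]-1,5-dihydro-2H-pyrrol-2-one
Conditions: NaOMe (2.2 equiv), MeOH, rt to 60 °C; then cold 1 M HCl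
Reagents that add atoms: none
Why: Lacey–Dieckmann cyclisation: the acetoacetamide carbanion attacks the methyl ester 5-exo-trig and the strongly acidic 3-acyltetramic acid is trapped as its sodium salt, which keeps C5–H from being deprotonated so that dehydration and retro-aldol cleavage should stay slow; partial epimerisation at C5 would be harmless.

Step 5
Reactants: 8
Product: 9 3-acetyl-5-[bromo(4-methoxyphenyl)methyl]-4-hydroxy-1,5-dihydro-2H-pyrrol-2-one (racemic, both diastereomers, used crude)
Conditions: HBr (33 % in AcOH, 3 equiv), CH2Cl2, 0 °C; volatiles removed with toluene below 25 °C; no base, no chromatography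
Reagents that add atoms: hydrogen bromide, Br
Why: The p-methoxyphenyl group allows SN1 ionisation of the protonated benzylic alcohol and bromide captures the cation, excess HBr holding the addition–elimination balance on the side of the bromide, while the acylamino and keto groups on the neighbouring C5 temper ionisation enough for the bromide to be handled briefly without base.

Step 6
Reactants: 9
Product: 10 3-acetyl-4-hydroxy-5-(4-methoxyphenyl)-5,6-dihydropyridin-2(1H)-one (racemic)
Conditions: Bu3SnH (1.3 equiv), AIBN (0.2 equiv), degassed benzene, 80 °C; 9 and the stannane/AIBN solution added from separate syringe pumps over 8 h (final 5 mM in 9); product extracted into aq. NaHCO3, tin residues washed out with hexane, acidified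
Reagents that add atoms: none
Why: Proposed new method: the stannyl radical abstracts bromine from 9 to give the anisyl-stabilised benzylic radical, which attacks the adjacent ring carbon C4 (a ketone carbon in the keto tautomer, the β-carbon of a doubly acceptor-substituted enol in the chelated tautomer) to give a bicyclo[3.1.0] oxygen- or C3-centred radical, and β-scission of the ring-fusion bond C4–Cα then gives the α-amido radical of the six-membered lactam, which takes hydrogen from tin; this 1,2-shift of an acyl carbon has not been shown on tetramic acids, the closest known reactions being the Dowd–Beckwith one-carbon expansion of 2-(halomethyl) β-keto esters and neophyl-type 1,2-acyl migrations. The six-membered ring is closed in two stages, a 3-exo-trig closure (new bond C4–Cβ, which is C4–C5 of 10) followed by fragmentation of the old C4–Cα bond, so the ring arises by enlargement and not by a direct 6-endo closure. The only new stereocentre, C5 of 10, is formed without any controlling element and as a racemate, which is acceptable because step 7 makes it trigonal. The selectivity needed is rearrangement before hydrogen transfer to the benzylic radical: that radical abstracts from Bu3SnH only slowly, the stannane is kept at a low stationary concentration, and the other closures open to it (4-exo onto C3, attack on the acetyl group) would give a cyclobutane or a bridgehead radical and are not expected. Re-opening of the cyclopropane by its exocyclic bond merely regenerates the benzylic radical, whereas the rearranged nucleophilic α-amido radical should be trapped quickly and pull the sequence towards 10; any 6-bromo compound formed by bromine-atom transfer would lose HBr to pyridone 11 and converge in step 7.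

Step 7
Reactants: 10
Product: 11 3-acetyl-4-hydroxy-5-(4-methoxyphenyl)pyridin-2(1H)-one
Conditions: DDQ (1.2 equiv), 1,4-dioxane, 80 °C
Reagents that add atoms: none
Why: DDQ abstracts hydride from the enolised dihydropyridone, whose C5–H is benzylic and next to the C4 oxygen function and whose C6–H is α to nitrogen, and proton loss gives the aromatic 4-hydroxy-2-pyridone (dehydrogenation driven by aromatisation), removing the stereocentre of 10.

Step 8
Reactants: 11
Product: 12 3-acetyl-4-hydroxy-5-(4-hydroxyphenyl)pyridin-2(1H)-one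
Conditions: BBr3 (4 equiv), CH2Cl2, −78 °C to rt; MeOH, then H2O
Reagents that add atoms: none
Why: BBr3 cleaves the aryl methyl ether through the aryloxyborane (Lewis-acid demethylation), and the acylpyridone, held meanwhile as a boron chelate, is released unchanged on methanolysis.

Step 9
Reactants: 12
Product: 13 3-acetyl-4-hydroxy-5-(1-hydroxy-4-oxocyclohexa-2,5-dien-1-yl)pyridin-2(1H)-one
Conditions: PhI(OAc)2 (1.1 equiv), MeCN–H2O 3:1, 0 °C; cold extractive work-up, crude 13 used at once
Reagents that add atoms: water, O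
Why: Ligand exchange of the phenol on hypervalent iodine and loss of PhI give a phenoxenium-type species that water captures at the substituted para carbon (oxidative dearomatisation of a 4-substituted phenol to a p-quinol), while the chelated, acyl-deactivated hydroxypyridone should not compete; 13 is not stored because its enol oxygen can add reversibly to the dienone.

Step 10
Reactants: 13
Product: 14 3-acetyl-4-hydroxy-5-(1-hydroxy-4-oxocyclohexyl)pyridin-2(1H)-one
Conditions: H2 (1 atm), 5 % Rh/Al2O3, Et3N (1.2 equiv), EtOAc–MeOH, rt; then dilute citric acid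
Reagents that add atoms: none
Why: Rhodium on alumina saturates the two enone C=C bonds at one atmosphere with little hydrogenolysis of the tertiary doubly allylic C–O bond, and Et3N keeps the pyridone as its delocalised anion, a good leaving group, so that any oxa-Michael adduct of the 4-oxygen re-opens by E1cB and is drained to 14.

Step 11
Reactants: 14
Product: 15 3-acetyl-5-(cis-1,4-dihydroxycyclohexyl)-4-hydroxypyridin-2(1H)-one (hydroxyls cis)
Conditions: NaBH4 (3 equiv), MeOH, −20 to 0 °C; minor trans-diol removed by crystallisation or chromatography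
Reagents that add atoms: none
Why: Axial hydride delivery to the chair that carries the bulky pyridonyl group equatorial and the tertiary hydroxyl axial should give mainly the equatorial secondary alcohol, that is the diol with both hydroxyls on one face, while the acetyl group is part of the deprotonated pyridone and is not reduced.

Step 12
Reactants: 15
Product: 17 3-acetyl-5-[cis-1,4-bis(triethylsilyloxy)cyclohexyl]-4-hydroxypyridin-2(1H)-one, via tetrakis(triethylsilyl) derivative 16 (not isolated)
Conditions: TESOTf (5 equiv), 2,6-lutidine (7 equiv), CH2Cl2, −78 to 0 °C; then K2CO3 (0.2 equiv), MeOH, 0 °C, short contact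
Reagents that add atoms: triethylsilyl trifluoromethanesulfonate, CC[Si](CC)(CC)OS(=O)(=O)C(F)(F)F
Why: The silyl triflate silylates all four oxygens, the hindered tertiary alcohol included, and brief methanolysis then cleaves only the two labile pyridyl silyl ethers, leaving the alkyl triethylsilyl ethers that keep the polyanion of step 21 to three charges.

Step 13
Reactants: 18 ((R)-4-benzyl-1,3-oxazolidin-2-one) and 19 (butanoyl chloride)
Product: 20 (R)-4-benzyl-3-butanoyl-1,3-oxazolidin-2-one
Conditions: n-BuLi (1.0 equiv), THF, −78 °C; then 19, −78 to 0 °C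
Reagents that add atoms: none
Why: N-Acylation of the lithiated oxazolidinone with the acid chloride is the standard entry to the chiral imide.

Step 14
Reactants: 20
Product: 21 (R)-4-benzyl-3-[(S)-2-(hydroxymethyl)butanoyl]-1,3-oxazolidin-2-one
Conditions: TiCl4 (1.05 equiv), i-Pr2NEt (1.1 equiv), CH2Cl2, 0 °C; then 1,3,5-trioxane (1.1 equiv), TiCl4 (1.05 equiv), 0 °C
Reagents that add atoms: 1,3,5-trioxane, C1OCOCO1
Why: The chelated Z titanium enolate of the imide is hydroxymethylated by TiCl4-activated trioxane on the face opposite the benzyl group (Evans auxiliary-controlled hydroxymethylation), which sets the future C8' with the (S) descriptor in 21, corresponding to 8'R in the target.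

Step 15
Reactants: 21
Product: 22 (R)-4-benzyl-3-[(S)-2-({[tert-butyl(dimethyl)silyl]oxy}methyl)butanoyl]-1,3-oxazolidin-2-one
Conditions: TBSCl (1.2 equiv), imidazole (2.5 equiv), DMF, rt
Reagents that add atoms: tert-butyldimethylsilyl chloride, CC(C)(C)[Si](C)(C)Cl
Why: Imidazole-promoted silylation of the primary alcohol blocks retro-aldol loss of formaldehyde and differentiates the two oxygen-bearing arms.

Step 16
Reactants: 22
Product: 23 (R)-2-({[tert-butyl(dimethyl)silyl]oxy}methyl)butan-1-ol
Conditions: LiBH4 (1.5 equiv), H2O (1.5 equiv), Et2O, 0 °C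
Reagents that add atoms: none
Why: Borohydride reduces the exocyclic imide carbonyl and releases the auxiliary (reductive auxiliary cleavage) without touching the stereocentre; the low temperature is chosen to suppress 1,3-silyl migration, which would exchange the two arms.

Step 17
Reactants: 23
Product: 24 (S)-2-({[tert-butyl(dimethyl)silyl]oxy}methyl)butanal
Conditions: TEMPO (10 mol %), PhI(OAc)2 (1.2 equiv), CH2Cl2, rt; used without delay
Reagents that add atoms: none
Why: Oxoammonium-mediated oxidation stops at the aldehyde under nearly neutral conditions, so the α-stereocentre should not epimerise.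

Step 18
Reactants: 24 and 25 (triethyl (E)-4-phosphonocrotonate)
Product: 26 ethyl (2E,4E,6R)-6-({[tert-butyl(dimethyl)silyl]oxy}methyl)octa-2,4-dienoate
Conditions: LiHMDS (1.1 equiv), THF, −78 °C; then 24, −78 to 0 °C
Reagents that add atoms: none
Why: Vinylogous Horner–Wadsworth–Emmons olefination with the stabilised phosphonate anion gives the E,E-dienoate under thermodynamic control, and the weakly basic anion should leave the α-stereocentre intact.

Step 19
Reactants: 26
Product: 27 (2E,4E,6R)-6-({[tert-butyl(dimethyl)silyl]oxy}methyl)octa-2,4-dien-1-ol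
Conditions: i-Bu2AlH (2.3 equiv), CH2Cl2, −78 °C; Rochelle salt work-up
Reagents that add atoms: none
Why: The aluminium hydride reduces the conjugated ester 1,2 to the dienol without conjugate reduction.

Step 20
Reactants: 27
Product: 28 (2E,4E,6R)-6-({[tert-butyl(dimethyl)silyl]oxy}methyl)octa-2,4-dienal
Conditions: MnO2 (15 equiv), CH2Cl2, rt
Reagents that add atoms: none
Why: MnO2 oxidises the allylic alcohol selectively to the dienal without isomerising the diene.

Step 21
Reactants: 17 and 28
Product: 29 5-[cis-1,4-bis(triethylsilyloxy)cyclohexyl]-3-[(4E,6E,8R)-8-({[tert-butyl(dimethyl)silyl]oxy}methyl)-3-hydroxydeca-4,6-dienoyl]-4-hydroxypyridin-2(1H)-one (both C3' epimers)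
Conditions: LDA (3.5 equiv), THF, −78 to −20 °C; then 28, −78 °C; AcOH quench
Reagents that add atoms: none
Why: Threefold deprotonation (N–H, 4-OH, acetyl CH3) gives a trianion whose terminal carbanion is the most reactive site and adds 1,2 to the dienal (polyanion aldol addition, as used for 3-acyltetramic acids and 3-acetyl-4-hydroxypyridones); the new carbinol centre is uncontrolled and is removed in step 22.

Step 22
Reactants: 29
Product: 30 5-[cis-1,4-bis(triethylsilyloxy)cyclohexyl]-3-[(2E,4E,6E,8R)-8-({[tert-butyl(dimethyl)silyl]oxy}methyl)deca-2,4,6-trienoyl]-4-hydroxypyridin-2(1H)-one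
Conditions: CSA (0.2 equiv), CH2Cl2, 0 °C to rt
Reagents that add atoms: none
Why: Acid-catalysed dehydration of the dienylic β-hydroxy ketone by loss of the C2' proton gives the fully conjugated trienone, the 2E geometry following from thermodynamic control, under conditions mild enough for the silyl ethers.

Step 23
Reactants: 30
Product: 33 5-[cis-1,4-bis(triethylsilyloxy)cyclohexyl]-3-[(2E,4E,6E,8R)-8-({[tert-butyl(dimethyl)silyl]oxy}methyl)deca-2,4,6-trienoyl]-1,4-dihydroxypyridin-2(1H)-one, via bis(trimethylsilyloxy)pyridine 31 (not isolated), via pyridine N-oxide 32 (not isolated)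
Conditions: BSA (4 equiv), CH2Cl2, rt; then MoO5·DMF (1.5 equiv), CH2Cl2, rt, dark; aq. Na4EDTA, then dilute citric acid
Reagents that add atoms: oxodiperoxomolybdenum–DMF complex MoO5·DMF, CN(C)C=O.O=[Mo]12(OO1)OO2 (the N–O oxygen); N,O-bis(trimethylsilyl)acetamide, CC(=N[Si](C)(C)C)O[Si](C)(C)C (silyl groups of 31 and 32 only)
Why: O-Silylation turns the pyridone into a 2,4-bis(silyloxy)pyridine whose ring nitrogen is oxidised by the peroxomolybdenum complex, and hydrolysis of the silylated N-oxide gives the cyclic hydroxamic acid (the known conversion of silylated 2-pyridones into 1-hydroxy-2-pyridones); the electrophilic peroxo reagent should react only slowly with the acceptor-substituted triene at rt.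

Step 24
Reactants: 33
Product: 34 1,4-dihydroxy-5-(cis-1,4-dihydroxycyclohexyl)-3-[(2E,4E,6E,8R)-8-(hydroxymethyl)deca-2,4,6-trienoyl]pyridin-2(1H)-one (target)
Conditions: HF·pyridine, pyridine, THF, 0 °C to rt
Reagents that add atoms: none
Why: Buffered fluoride-mediated desilylation removes the primary tert-butyldimethylsilyl and both triethylsilyl ethers without ionising the tertiary carbinol and without affecting the triene or the N-hydroxy group.

**Compound list**

1 | methyl isocyanoacetate | [C-]#[N+]CC(=O)OC | starting material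
2 | 4-methoxybenzaldehyde | COc1ccc(C=O)cc1 | starting material
3 | methyl (4S*,5R*)-5-(4-methoxyphenyl)-4,5-dihydro-1,3-oxazole-4-carboxylate (racemic trans) | COc1ccc(cc1)[C@H]1OC=N[C@@H]1C(=O)OC | intermediate
4 | methyl (2S*,3R*)-2-amino-3-(formyloxy)-3-(4-methoxyphenyl)propanoate hydrochloride (racemic, not isolated) | COc1ccc(cc1)[C@@H](OC=O)[C@H](N)C(=O)OC.Cl | intermediate
5 | methyl (2S*,3R*)-2-amino-3-hydroxy-3-(4-methoxyphenyl)propanoate hydrochloride (racemic threo) | COc1ccc(cc1)[C@@H](O)[C@H](N)C(=O)OC.Cl | intermediate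
6 | diketene (4-methylideneoxetan-2-one) | C=C1CC(=O)O1 | starting material
7 | methyl (2S*,3R*)-3-hydroxy-3-(4-methoxyphenyl)-2-(3-oxobutanoylamino)propanoate (racemic) | COc1ccc(cc1)[C@@H](O)[C@H](NC(=O)CC(C)=O)C(=O)OC | intermediate
8 | (5S*)-3-acetyl-4-hydroxy-5-[(R*)-hydroxy(4-methoxyphenyl)methyl]-1,5-dihydro-2H-pyrrol-2-one (racemic) | CC(=O)C1=C(O)[C@H]([C@H](O)c2ccc(OC)cc2)NC1=O | intermediate
9 | 3-acetyl-5-[bromo(4-methoxyphenyl)methyl]-4-hydroxy-1,5-dihydro-2H-pyrrol-2-one (racemic, both diastereomers) | CC(=O)C1=C(O)C(C(Br)c2ccc(OC)cc2)NC1=O | intermediate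
10 | 3-acetyl-4-hydroxy-5-(4-methoxyphenyl)-5,6-dihydropyridin-2(1H)-one (racemic) | CC(=O)C1=C(O)C(c2ccc(OC)cc2)CNC1=O | intermediate
11 | 3-acetyl-4-hydroxy-5-(4-methoxyphenyl)pyridin-2(1H)-one | CC(=O)c1c(O)c(-c2ccc(OC)cc2)c[nH]c1=O | intermediate
12 | 3-acetyl-4-hydroxy-5-(4-hydroxyphenyl)pyridin-2(1H)-one | CC(=O)c1c(O)c(-c2ccc(O)cc2)c[nH]c1=O | intermediate
13 | 3-acetyl-4-hydroxy-5-(1-hydroxy-4-oxocyclohexa-2,5-dien-1-yl)pyridin-2(1H)-one | CC(=O)c1c(O)c(C2(O)C=CC(=O)C=C2)c[nH]c1=O | intermediate
14 | 3-acetyl-4-hydroxy-5-(1-hydroxy-4-oxocyclohexyl)pyridin-2(1H)-one | CC(=O)c1c(O)c(C2(O)CCC(=O)CC2)c[nH]c1=O | intermediate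
15 | 3-acetyl-5-(cis-1,4-dihydroxycyclohexyl)-4-hydroxypyridin-2(1H)-one (hydroxyls cis) | CC(=O)c1c(O)c([C@]2(O)CC[C@@H](O)CC2)c[nH]c1=O | intermediate
16 | 1-{5-[cis-1,4-bis(triethylsilyloxy)cyclohexyl]-2,4-bis(triethylsilyloxy)pyridin-3-yl}ethanone (not isolated) | CC(=O)c1c(O[Si](CC)(CC)CC)c([C@]2(O[Si](CC)(CC)CC)CC[C@@H](O[Si](CC)(CC)CC)CC2)cnc1O[Si](CC)(CC)CC | intermediate
17 | 3-acetyl-5-[cis-1,4-bis(triethylsilyloxy)cyclohexyl]-4-hydroxypyridin-2(1H)-one | CC(=O)c1c(O)c([C@]2(O[Si](CC)(CC)CC)CC[C@@H](O[Si](CC)(CC)CC)CC2)c[nH]c1=O | intermediate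
18 | (R)-4-benzyl-1,3-oxazolidin-2-one | O=C1N[C@H](Cc2ccccc2)CO1 | starting material
19 | butanoyl chloride | CCCC(=O)Cl | starting material
20 | (R)-4-benzyl-3-butanoyl-1,3-oxazolidin-2-one | CCCC(=O)N1[C@H](Cc2ccccc2)COC1=O | intermediate
21 | (R)-4-benzyl-3-[(S)-2-(hydroxymethyl)butanoyl]-1,3-oxazolidin-2-one | CC[C@H](C(=O)N1[C@H](Cc2ccccc2)COC1=O)CO | intermediate
22 | (R)-4-benzyl-3-[(S)-2-({[tert-butyl(dimethyl)silyl]oxy}methyl)butanoyl]-1,3-oxazolidin-2-one | CC[C@H](C(=O)N1[C@H](Cc2ccccc2)COC1=O)CO[Si](C)(C)C(C)(C)C | intermediate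
23 | (R)-2-({[tert-butyl(dimethyl)silyl]oxy}methyl)butan-1-ol | CC[C@H](CO)CO[Si](C)(C)C(C)(C)C | intermediate
24 | (S)-2-({[tert-butyl(dimethyl)silyl]oxy}methyl)butanal | CC[C@H](C=O)CO[Si](C)(C)C(C)(C)C | intermediate
25 | triethyl (E)-4-phosphonocrotonate | CCOC(=O)/C=C/CP(=O)(OCC)OCC | starting material
26 | ethyl (2E,4E,6R)-6-({[tert-butyl(dimethyl)silyl]oxy}methyl)octa-2,4-dienoate | CC[C@H](/C=C/C=C/C(=O)OCC)CO[Si](C)(C)C(C)(C)C | intermediate
27 | (2E,4E,6R)-6-({[tert-butyl(dimethyl)silyl]oxy}methyl)octa-2,4-dien-1-ol | CC[C@H](/C=C/C=C/CO)CO[Si](C)(C)C(C)(C)C | intermediate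
28 | (2E,4E,6R)-6-({[tert-butyl(dimethyl)silyl]oxy}methyl)octa-2,4-dienal | CC[C@H](/C=C/C=C/C=O)CO[Si](C)(C)C(C)(C)C | intermediate
29 | 5-[cis-1,4-bis(triethylsilyloxy)cyclohexyl]-3-[(4E,6E,8R)-8-({[tert-butyl(dimethyl)silyl]oxy}methyl)-3-hydroxydeca-4,6-dienoyl]-4-hydroxypyridin-2(1H)-one (both C3' epimers) | CC[C@H](/C=C/C=C/C(O)CC(=O)c1c(O)c([C@]2(O[Si](CC)(CC)CC)CC[C@@H](O[Si](CC)(CC)CC)CC2)c[nH]c1=O)CO[Si](C)(C)C(C)(C)C | intermediate
30 | 5-[cis-1,4-bis(triethylsilyloxy)cyclohexyl]-3-[(2E,4E,6E,8R)-8-({[tert-butyl(dimethyl)silyl]oxy}methyl)deca-2,4,6-trienoyl]-4-hydroxypyridin-2(1H)-one | CC[C@H](/C=C/C=C/C=C/C(=O)c1c(O)c([C@]2(O[Si](CC)(CC)CC)CC[C@@H](O[Si](CC)(CC)CC)CC2)c[nH]c1=O)CO[Si](C)(C)C(C)(C)C | intermediate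
31 | (2E,4E,6E,8R)-1-{5-[cis-1,4-bis(triethylsilyloxy)cyclohexyl]-2,4-bis(trimethylsilyloxy)pyridin-3-yl}-8-({[tert-butyl(dimethyl)silyl]oxy}methyl)deca-2,4,6-trien-1-one (not isolated) | CC[C@H](/C=C/C=C/C=C/C(=O)c1c(O[Si](C)(C)C)c([C@]2(O[Si](CC)(CC)CC)CC[C@@H](O[Si](CC)(CC)CC)CC2)cnc1O[Si](C)(C)C)CO[Si](C)(C)C(C)(C)C | intermediate
32 | pyridine 1-oxide of 31 (not isolated) | CC[C@H](/C=C/C=C/C=C/C(=O)c1c(O[Si](C)(C)C)c([C@]2(O[Si](CC)(CC)CC)CC[C@@H](O[Si](CC)(CC)CC)CC2)c[n+]([O-])c1O[Si](C)(C)C)CO[Si](C)(C)C(C)(C)C | intermediate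
33 | 5-[cis-1,4-bis(triethylsilyloxy)cyclohexyl]-3-[(2E,4E,6E,8R)-8-({[tert-butyl(dimethyl)silyl]oxy}methyl)deca-2,4,6-trienoyl]-1,4-dihydroxypyridin-2(1H)-one | CC[C@H](/C=C/C=C/C=C/C(=O)c1c(O)c([C@]2(O[Si](CC)(CC)CC)CC[C@@H](O[Si](CC)(CC)CC)CC2)cn(O)c1=O)CO[Si](C)(C)C(C)(C)C | intermediate
34 | 1,4-dihydroxy-5-(cis-1,4-dihydroxycyclohexyl)-3-[(2E,4E,6E,8R)-8-(hydroxymethyl)deca-2,4,6-trienoyl]pyridin-2(1H)-one | CC[C@H](/C=C/C=C/C=C/C(=O)c1c(O)c([C@]2(O)CC[C@@H](O)CC2)cn(O)c1=O)CO | target

**Step count**

Total: 24 steps. Longest linear sequence: 16 steps (steps 1–12 and 21–24); the dienal branch is steps 13–20.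

**Steps most likely to fail**

1. Step 6 (radical ring expansion). What may go wrong: hydrogen transfer to the benzylic radical before the acyl shift, which would give the unrearranged 5-(4-methoxybenzyl)tetramic acid; re-opening of the cyclopropane intermediate only by its exocyclic bond; or thermal loss of HBr from 9 before the chain starts. Fallback by known chemistry, forming the six-membered lactam directly: it sets out from diketene 6 and returns at pyridone 11. Ethyl (4-methoxyphenyl)acetate F1 (purchased) is formylated with ethyl formate and NaH to ethyl 3-hydroxy-2-(4-methoxyphenyl)prop-2-enoate F2. NH4OAc in hot EtOH converts this into ethyl 3-amino-2-(4-methoxyphenyl)prop-2-enoate F3. Diketene 6 acylates the enamine nitrogen, whose carbon terminus is blocked by the aryl group, to give ethyl 2-(4-methoxyphenyl)-3-(3-oxobutanoylamino)prop-2-enoate F4. NaOEt in EtOH then closes the ring by attack of the acetoacetamide carbanion on the ester (vinylogous Lacey–Dieckmann cyclisation), giving 11 and making steps 1–7 unnecessary.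

2. Step 5 (benzylic bromide). What may go wrong: ionisation of the anisylic C–Br bond and loss of HBr towards the conjugated 5-arylidene tetramic acid during concentration or while 9 waits in the syringe. Fallback with a radical precursor that cannot eliminate: it sets out from carbinol 8 and returns at dihydropyridone 10. Treatment of 8 with PhSeH in TFA/CH2Cl2 at 0 °C traps the anisylic cation as 3-acetyl-4-hydroxy-5-[(4-methoxyphenyl)(phenylselanyl)methyl]-1,5-dihydro-2H-pyrrol-2-one F5. This selenide can be purified and stored, and is then submitted to Bu3SnH/AIBN under the slow-addition conditions of step 6; homolytic substitution at selenium generates the same benzylic radical.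

3. Step 23 (N-hydroxylation). What may go wrong: sluggish N-oxidation of the acyl-deactivated silyloxypyridine, with competing oxidation of the triene on prolonged exposure. Fallback by oxidising before the polyene is present: it sets out from acetylpyridone 17 and returns at 33. BSA converts 17 into 1-{5-[cis-1,4-bis(triethylsilyloxy)cyclohexyl]-2,4-bis(trimethylsilyloxy)pyridin-3-yl}ethanone F6. MoO5·DMF oxidises this to its pyridine 1-oxide F7, and aqueous work-up gives 3-acetyl-5-[cis-1,4-bis(triethylsilyloxy)cyclohexyl]-1,4-dihydroxypyridin-2(1H)-one F8. The tetra-anion of F8 (LDA, 4.5 equiv, THF, −78 °C) adds to dienal 28 to give the 3-hydroxydeca-4,6-dienoyl adduct F9, which is dehydrated with CSA as in step 22 to give 33.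

Further compounds
F1 | step 6 | ethyl (4-methoxyphenyl)acetate (purchased) | CCOC(=O)Cc1ccc(OC)cc1
F2 | step 6 | ethyl 3-hydroxy-2-(4-methoxyphenyl)prop-2-enoate | CCOC(=O)C(=CO)c1ccc(OC)cc1
F3 | step 6 | ethyl 3-amino-2-(4-methoxyphenyl)prop-2-enoate | CCOC(=O)C(=CN)c1ccc(OC)cc1
F4 | step 6 | ethyl 2-(4-methoxyphenyl)-3-(3-oxobutanoylamino)prop-2-enoate | CCOC(=O)C(=CNC(=O)CC(C)=O)c1ccc(OC)cc1
F5 | step 5 | 3-acetyl-4-hydroxy-5-[(4-methoxyphenyl)(phenylselanyl)methyl]-1,5-dihydro-2H-pyrrol-2-one (racemic, both diastereomers) | CC(=O)C1=C(O)C(C([Se]c2ccccc2)c2ccc(OC)cc2)NC1=O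
F6 | step 23 | 1-{5-[cis-1,4-bis(triethylsilyloxy)cyclohexyl]-2,4-bis(trimethylsilyloxy)pyridin-3-yl}ethanone | CC(=O)c1c(O[Si](C)(C)C)c([C@]2(O[Si](CC)(CC)CC)CC[C@@H](O[Si](CC)(CC)CC)CC2)cnc1O[Si](C)(C)C
F7 | step 23 | pyridine 1-oxide of F6 | CC(=O)c1c(O[Si](C)(C)C)c([C@]2(O[Si](CC)(CC)CC)CC[C@@H](O[Si](CC)(CC)CC)CC2)c[n+]([O-])c1O[Si](C)(C)C
F8 | step 23 | 3-acetyl-5-[cis-1,4-bis(triethylsilyloxy)cyclohexyl]-1,4-dihydroxypyridin-2(1H)-one | CC(=O)c1c(O)c([C@]2(O[Si](CC)(CC)CC)CC[C@@H](O[Si](CC)(CC)CC)CC2)cn(O)c1=O
F9 | step 23 | 5-[cis-1,4-bis(triethylsilyloxy)cyclohexyl]-3-[(4E,6E,8R)-8-({[tert-butyl(dimethyl)silyl]oxy}methyl)-3-hydroxydeca-4,6-dienoyl]-1,4-dihydroxypyridin-2(1H)-one (both C3' epimers) | CC[C@H](/C=C/C=C/C(O)CC(=O)c1c(O)c([C@]2(O[Si](CC)(CC)CC)CC[C@@H](O[Si](CC)(CC)CC)CC2)cn(O)c1=O)CO[Si](C)(C)C(C)(C)C
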